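**Plan**
- Cuts, in retrosynthetic order: the C4–O ester bond; the enal back to a C6–CH2OH group with the alkene at C7=C8; C4–O back to C4–Si. Then C3a–C8a and C4–C5 are cut together, and finally C1–C8a.
- Enabling feature: the five- and seven-membered rings share only the C3a–C8a bond. C1–C2–C3 is a three-atom bridge between a C3a≡C4 alkyne and a C8a=C8 alkene. C8 carries a cyclopropane made of C7, C6 and C5, and opening C7–C5 supplies five of the seven ring carbons.
- Forward order: fragment C1–C4 (with isopropyl) and fragment C5–C8a (with methyl) are joined at C1–C8a by sp3–sp2 coupling. One rhodium step then closes both rings. The C4 silane becomes ketone, alcohol and ester, and the C6 side chain becomes the enal.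
- Stereochemistry: C3 comes from (R)-2-hydroxy-3-methylbutanoic acid by self-regeneration of the stereocentre, and C6/C7 from (S)-glycidol. C8a is set by chirality transfer from C7 in the stereospecific ring opening. C3a is set by equilibration and C4 by hydroxyl-directed hydride delivery. C6 is erased at the end.

Key step: step 14

Assumption: the labels C1–C8a used for all intermediates are the hydroazulene positions these atoms take in the target, and β means the face of the angular methyl group.

Step 1
Reactants: 1 (R)-2-hydroxy-3-methylbutanoic acid; 2 pivalaldehyde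
Product: 3 (2R,5R)-2-tert-butyl-5-isopropyl-1,3-dioxolan-4-one (2,5-cis)
Conditions: p-TsOH (cat.), H2SO4 (cat.), pentane, reflux, Dean–Stark; crystallisation
Reagents that add atoms: none
Why: Acid-catalysed acetalisation with water removal should give the 2,5-cis dioxolanone as the thermodynamic product, so the configuration of 1 is copied onto the new acetal centre (first half of self-regeneration of stereocentres).

Step 2
Reactants: 3 (2R,5R)-2-tert-butyl-5-isopropyl-1,3-dioxolan-4-one; 4 allyl bromide
Product: 6 (2R,5R)-5-allyl-2-tert-butyl-5-isopropyl-1,3-dioxolan-4-one (allyl trans to tert-butyl), via lithium enolate 5 (not isolated)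
Conditions: LDA, THF, −78 °C; allyl bromide, −78 → −30 °C
Reagents that add atoms: none
Why: Enolate alkylation with a reactive allylic halide: the planar enolate keeps only the acetal centre, whose tert-butyl group blocks one face, so allyl enters where hydrogen had been and C3 is rebuilt with overall retention as the fully substituted (R) centre.

Step 3
Reactants: 6 (2R,5R)-5-allyl-2-tert-butyl-5-isopropyl-1,3-dioxolan-4-one
Product: 9 (R)-3-isopropylhex-5-en-1-yn-3-ol, via lactol 7 (not isolated), via hydroxy aldehyde 8 (not isolated)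
Conditions: DIBAL-H, CH2Cl2, −78 °C; MeOH, then K2CO3, Ohira–Bestmann reagent (excess), 0 °C → rt
Reagents that add atoms: dimethyl (1-diazo-2-oxopropyl)phosphonate COP(=O)(OC)C(=[N+]=[N-])C(C)=O
Why: Partial reduction of the lactone-type carbonyl stops at the aluminium lactolate, basic methanol unravels lactol 7 to pivalaldehyde and the non-enolisable aldehyde 8, and Ohira–Bestmann homologation turns CHO into the C3a≡C4 alkyne without touching C3.

Step 4
Reactants: 9 (R)-3-isopropylhex-5-en-1-yn-3-ol
Product: 10 (R)-triethyl[(3-isopropylhex-5-en-1-yn-3-yl)oxy]silane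
Conditions: TESOTf, 2,6-lutidine, CH2Cl2, 0 °C
Reagents that add atoms: triethylsilyl triflate CC[Si](CC)(CC)OS(=O)(=O)C(F)(F)F
Why: Silyl triflate silylation is the standard way to cap a hindered tertiary propargylic alcohol, which is needed because the later organozinc reagent does not tolerate a free hydroxyl group.

Step 5
Reactants: 10 (R)-triethyl[(3-isopropylhex-5-en-1-yn-3-yl)oxy]silane
Product: 12 (R)-benzyl[3-isopropyl-3-(triethylsilyloxy)hex-5-en-1-yn-1-yl]dimethylsilane, via lithium acetylide 11 (not isolated)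
Conditions: n-BuLi, THF, −78 °C; BnMe2SiCl, −78 °C → rt
Reagents that add atoms: benzyl(chloro)dimethylsilane C[Si](C)(Cl)Cc1ccccc1
Why: Deprotonation of the terminal alkyne and C-silylation with a chlorosilane; the benzyldimethylsilyl group survives the coming steps yet can be unmasked by fluoride for a Tamao–Fleming oxidation.

Step 6
Reactants: 12 (R)-benzyl[3-isopropyl-3-(triethylsilyloxy)hex-5-en-1-yn-1-yl]dimethylsilane
Product: 14 (R)-5-[benzyl(dimethyl)silyl]-3-isopropyl-3-(triethylsilyloxy)pent-4-yn-1-ol, via aldehyde 13 (not isolated)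
Conditions: O3, CH2Cl2/MeOH, −78 °C (Sudan III end point); NaBH4, −78 → 0 °C
Reagents that add atoms: ozone [O-][O+]=O
Why: Ozonolysis with reductive work-up: ozone attacks the terminal alkene far faster than the silylalkyne or the arene, and borohydride takes aldehyde 13 straight to the C1 alcohol, leaving exactly the C2–C1 two-carbon arm.

Step 7
Reactants: 14 (R)-5-[benzyl(dimethyl)silyl]-3-isopropyl-3-(triethylsilyloxy)pent-4-yn-1-ol
Product: 15 (R)-benzyl[5-iodo-3-isopropyl-3-(triethylsilyloxy)pent-1-yn-1-yl]dimethylsilane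
Conditions: I2, PPh3, imidazole, CH2Cl2, 0 °C
Reagents that add atoms: iodine II
Why: Appel-type iodination of an unhindered primary alcohol under buffered conditions that leave both silyl groups alone.

Step 8
Reactants: 16 (S)-glycidol
Product: 17 (R)-2-{[(4-methoxybenzyl)oxy]methyl}oxirane
Conditions: NaH, PMBCl, Bu4NI (cat.), DMF, 0 °C → rt
Reagents that add atoms: 4-methoxybenzyl chloride COc1ccc(CCl)cc1
Why: Williamson etherification; the degenerate Payne shift of the glycidol alkoxide returns the same enantiomer, so the future C6 centre is preserved (only the descriptor changes), and PMB is chosen because it outlasts the fluoride of step 15.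

Step 9
Reactants: 17 (R)-2-{[(4-methoxybenzyl)oxy]methyl}oxirane; 18 triethyl phosphonoacetate
Product: 20 ethyl (1R,2R)-2-{[(4-methoxybenzyl)oxy]methyl}cyclopropane-1-carboxylate (trans), via sodium phosphonate 19 (not isolated)
Conditions: NaH, toluene, rt; then 17, 110 °C
Reagents that add atoms: none
Why: Wadsworth–Emmons cyclopropanation: the phosphonate anion opens the epoxide at CH2 (future C5), phosphoryl migrates to the alkoxide and the ester enolate displaces phosphate in a 3-exo-tet SN2 closure with inversion at C6, the trans relationship at C7 following from the less crowded closure.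

Step 10
Reactants: 20 ethyl (1R,2R)-2-{[(4-methoxybenzyl)oxy]methyl}cyclopropane-1-carboxylate
Product: 22 1-({[(1R,2R)-2-ethynylcyclopropyl]methoxy}methyl)-4-methoxybenzene, via cyclopropanecarbaldehyde 21 (not isolated)
Conditions: DIBAL-H, CH2Cl2, −78 °C; MeOH, then K2CO3, Ohira–Bestmann reagent, 0 °C → rt
Reagents that add atoms: dimethyl (1-diazo-2-oxopropyl)phosphonate COP(=O)(OC)C(=[N+]=[N-])C(C)=O
Why: One-pot ester-to-alkyne conversion (partial reduction, then Ohira–Bestmann homologation); the ester carbon becomes C8, the new carbon becomes C8a, and the trans-cyclopropanecarbaldehyde is the stable epimer under the mild base.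

Step 11
Reactants: 22 1-({[(1R,2R)-2-ethynylcyclopropyl]methoxy}methyl)-4-methoxybenzene
Product: 24 1-methoxy-4-({[(1R,2R)-2-(prop-1-yn-1-yl)cyclopropyl]methoxy}methyl)benzene, via lithium acetylide 23 (not isolated)
Conditions: n-BuLi, THF, −78 °C; MeI, −78 °C → rt
Reagents that add atoms: iodomethane CI
Why: Alkylation of a lithium acetylide with iodomethane installs the carbon that becomes the angular methyl group.

Step 12
Reactants: 24 1-methoxy-4-({[(1R,2R)-2-(prop-1-yn-1-yl)cyclopropyl]methoxy}methyl)benzene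
Product: 26 1-[({(1R,2R)-2-[(E)-2-iodoprop-1-en-1-yl]cyclopropyl}methoxy)methyl]-4-methoxybenzene, via alkenylzirconocene 25 (not isolated)
Conditions: Cp2Zr(H)Cl (excess), THF, 40 °C; I2, 0 °C
Reagents that add atoms: iodine II
Why: Hydrozirconation–iodinolysis: syn Zr–H addition, equilibrated by excess Schwartz reagent to put zirconium on the less hindered methyl-bearing carbon (C8a), then iodination with retention, should give the E iodide with iodine trans to the cyclopropane.

Step 13
Reactants: 15 (R)-benzyl[5-iodo-3-isopropyl-3-(triethylsilyloxy)pent-1-yn-1-yl]dimethylsilane; 26 1-[({(1R,2R)-2-[(E)-2-iodoprop-1-en-1-yl]cyclopropyl}methoxy)methyl]-4-methoxybenzene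
Product: 28 benzyl{(3R,6E)-3-isopropyl-7-[(1S,2R)-2-{[(4-methoxybenzyl)oxy]methyl}cyclopropyl]-6-methyl-3-(triethylsilyloxy)hept-6-en-1-yn-1-yl}dimethylsilane, via alkylzinc iodide 27 (not isolated)
Conditions: 15, Zn dust, LiCl, THF, 40 °C; then 26, Pd(dppf)Cl2 (5 mol %), THF, 40 °C
Reagents that add atoms: none
Why: Negishi sp3–sp2 coupling: direct zinc insertion avoids an alkyllithium that could attack the silyl groups or the alkyne, and the palladium step keeps the alkene geometry, so C1 ends up trans to the cyclopropane (E).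

Step 14
Reactants: 28 benzyl{(3R,6E)-3-isopropyl-7-[(1S,2R)-2-{[(4-methoxybenzyl)oxy]methyl}cyclopropyl]-6-methyl-3-(triethylsilyloxy)hept-6-en-1-yn-1-yl}dimethylsilane
Product: 29 (3R,6R,8aR)-4-[benzyl(dimethyl)silyl]-3-isopropyl-6-{[(4-methoxybenzyl)oxy]methyl}-8a-methyl-3-(triethylsilyloxy)-1,2,3,5,6,8a-hexahydroazulene
Conditions: [Rh(CO)2Cl]2 (5 mol %), toluene (0.02 M), 110 °C
Reagents that add atoms: none
Why: Rh(I) binds the C8a=C8 alkene in the conformer that holds the cyclopropane over the metal, inserts into the unsubstituted C7–C5 bond to give a σ,π-allyl rhodacyclohexene, takes up the tethered alkyne by migratory insertion (C8a–C3a) and reductively eliminates (C4–C5), which is the known intramolecular rhodium-catalysed (5+2) cycloaddition of alkyne-tethered vinylcyclopropanes and tolerates silylalkynes and 2-substituted cyclopropanes. The cyclopentane closes by the tether-directed 5-exo-dig insertion and the cycloheptadiene by C(sp2)–C(sp3) reductive elimination from the eight-membered rhodacycle. C8a is the only new stereocentre: because a cis C7=C8 bond must result, the metal, C5 and the incoming C3a all sit on one face of the E alkene, and that face is fixed by the configuration of C7, so the (6R,7S) cyclopropane relays to (8aR) while C6 passes through unchanged. C3 does not decide the outcome; in the pairing chosen here its oxygen, not its isopropyl group, ends up on the methyl face of the new cyclopentane. The selectivity needed is cleavage of C7–C5 rather than C7–C6, which the trans CH2OPMB group secures by shielding the substituted bond; cleavage of C7–C6 would need the opposite alkene face, so any leakage should appear as a separable regioisomer and not as the C8a epimer. Release of ring strain pays for building the quaternary centre from a trisubstituted alkene.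

Step 15
Reactants: 29 (3R,6R,8aR)-4-[benzyl(dimethyl)silyl]-3-isopropyl-6-{[(4-methoxybenzyl)oxy]methyl}-8a-methyl-3-(triethylsilyloxy)-1,2,3,5,6,8a-hexahydroazulene
Product: 32 (3R,3aR,6R,8aR)-3-hydroxy-3-isopropyl-6-{[(4-methoxybenzyl)oxy]methyl}-8a-methyl-2,3,3a,5,6,8a-hexahydroazulen-4(1H)-one (trans-fused), via vinylsilanol 30 (not isolated), via enol 31 (not isolated)
Conditions: TBAF, THF, 0 °C → rt; then KHCO3, 30% H2O2, MeOH, rt → 40 °C
Reagents that add atoms: hydrogen peroxide OO
Why: Tamao–Fleming oxidation: fluoride removes the TES ether and the benzyl group on silicon, peroxide converts C4–Si into C4–O, and enol 31 tautomerises to the ketone, with C3a settling under the mildly basic medium as the trans-fused epimer in which C4 lies anti to the isopropyl group and its carbonyl can hydrogen-bond to C3–OH.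

Step 16
Reactants: 32 (3R,3aR,6R,8aR)-3-hydroxy-3-isopropyl-6-{[(4-methoxybenzyl)oxy]methyl}-8a-methyl-2,3,3a,5,6,8a-hexahydroazulen-4(1H)-one
Product: 33 (3R,3aS,4S,6R,8aR)-3-isopropyl-6-{[(4-methoxybenzyl)oxy]methyl}-8a-methyl-1,2,3,3a,4,5,6,8a-octahydroazulene-3,4-diol
Conditions: Me4NBH(OAc)3, MeCN/AcOH, −20 °C → rt
Reagents that add atoms: none
Why: Evans–Saksena reduction: the C3 hydroxyl exchanges onto boron and delivers hydride intramolecularly to the β face of C4 (the face of C3–OH and the angular methyl), which places the new hydroxyl group α as required (4S).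

Step 17
Reactants: 34 4-hydroxybenzoic acid
Product: 36 4-(tert-butyldimethylsilyloxy)benzoic acid, via bis-silyl derivative 35 (not isolated)
Conditions: TBSCl (2.2 equiv), imidazole, DMF, rt; then AcOH/THF/H2O, rt
Reagents that add atoms: tert-butyldimethylsilyl chloride CC(C)(C)[Si](C)(C)Cl
Why: Exhaustive silylation followed by selective hydrolysis of the much more labile silyl ester leaves the phenol masked and the acid free.

Step 18
Reactants: 33 (3R,3aS,4S,6R,8aR)-3-isopropyl-6-{[(4-methoxybenzyl)oxy]methyl}-8a-methyl-1,2,3,3a,4,5,6,8a-octahydroazulene-3,4-diol; 36 4-(tert-butyldimethylsilyloxy)benzoic acid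
Product: 37 (3R,3aS,4S,6R,8aR)-3-hydroxy-3-isopropyl-6-{[(4-methoxybenzyl)oxy]methyl}-8a-methyl-1,2,3,3a,4,5,6,8a-octahydroazulen-4-yl 4-(tert-butyldimethylsilyloxy)benzoate
Conditions: DCC, DMAP, CH2Cl2, rt
Reagents that add atoms: none
Why: Steglich esterification; only the secondary C4 hydroxyl should react because C3–OH is tertiary and flanked by isopropyl, and the C4–O bond is not broken, so the configuration is kept.

Step 19
Reactants: 37 (3R,3aS,4S,6R,8aR)-3-hydroxy-3-isopropyl-6-{[(4-methoxybenzyl)oxy]methyl}-8a-methyl-1,2,3,3a,4,5,6,8a-octahydroazulen-4-yl 4-(tert-butyldimethylsilyloxy)benzoate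
Product: 38 (3R,3aS,4S,6R,8aR)-3-hydroxy-6-(hydroxymethyl)-3-isopropyl-8a-methyl-1,2,3,3a,4,5,6,8a-octahydroazulen-4-yl 4-(tert-butyldimethylsilyloxy)benzoate
Conditions: DDQ, CH2Cl2/pH 7 buffer, 0 °C
Reagents that add atoms: none
Why: Oxidative PMB cleavage with DDQ proceeds by benzylic hydride abstraction from the electron-rich ether, towards which the aryl silyl ether, the ester and the isolated alkene are inert.

Step 20
Reactants: 38 (3R,3aS,4S,6R,8aR)-3-hydroxy-6-(hydroxymethyl)-3-isopropyl-8a-methyl-1,2,3,3a,4,5,6,8a-octahydroazulen-4-yl 4-(tert-butyldimethylsilyloxy)benzoate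
Product: 40 (3R,3aS,4S,8aR)-6-formyl-3-hydroxy-3-isopropyl-8a-methyl-1,2,3,3a,4,5,8,8a-octahydroazulen-4-yl 4-(tert-butyldimethylsilyloxy)benzoate, via unconjugated aldehyde 39 (not isolated)
Conditions: DMP, CH2Cl2, rt; aqueous wash; crude 39, DBU (0.2 equiv), CH2Cl2, rt
Reagents that add atoms: none
Why: Dess–Martin oxidation gives the β,γ-unsaturated aldehyde 39, whose doubly activated C6–H is removed by DBU, so reprotonation of the dienolate at C8 moves the alkene into conjugation (C6=C7) and erases the C6 stereocentre.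

Step 21
Reactants: 40 (3R,3aS,4S,8aR)-6-formyl-3-hydroxy-3-isopropyl-8a-methyl-1,2,3,3a,4,5,8,8a-octahydroazulen-4-yl 4-(tert-butyldimethylsilyloxy)benzoate
Product: 41 (3R,3aS,4S,8aR)-6-formyl-3-hydroxy-3-isopropyl-8a-methyl-1,2,3,3a,4,5,8,8a-octahydroazulen-4-yl 4-hydroxybenzoate (CNP0267880.1)
Conditions: TBAF/AcOH, THF, 0 °C
Reagents that add atoms: none
Why: Buffered fluoride cleaves the aryl silyl ether rapidly while the enal, the ester and the tertiary alcohol stay intact.

**Compound list**
1 | (R)-2-hydroxy-3-methylbutanoic acid | CC(C)[C@@H](O)C(=O)O | starting material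
2 | pivalaldehyde | CC(C)(C)C=O | starting material
3 | (2R,5R)-2-tert-butyl-5-isopropyl-1,3-dioxolan-4-one | CC(C)[C@H]1O[C@@H](C(C)(C)C)OC1=O | intermediate
4 | allyl bromide | C=CCBr | starting material
5 | lithium enolate of 3 | CC(C)C1=C([O-])O[C@H](C(C)(C)C)O1.[Li+] | intermediate
6 | (2R,5R)-5-allyl-2-tert-butyl-5-isopropyl-1,3-dioxolan-4-one | CC(C)[C@@]1(CC=C)O[C@@H](C(C)(C)C)OC1=O | intermediate
7 | (2R,5R)-5-allyl-2-tert-butyl-5-isopropyl-1,3-dioxolan-4-ol (lactol, C4 undefined) | CC(C)[C@@]1(CC=C)O[C@@H](C(C)(C)C)OC1O | intermediate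
8 | (R)-2-hydroxy-2-isopropylpent-4-enal | CC(C)[C@](C=O)(O)CC=C | intermediate
9 | (R)-3-isopropylhex-5-en-1-yn-3-ol | CC(C)[C@](C#C)(O)CC=C | intermediate
10 | (R)-triethyl[(3-isopropylhex-5-en-1-yn-3-yl)oxy]silane | CC(C)[C@](C#C)(O[Si](CC)(CC)CC)CC=C | intermediate
11 | lithium acetylide of 10 | CC(C)[C@](C#[C-])(O[Si](CC)(CC)CC)CC=C.[Li+] | intermediate
12 | (R)-benzyl[3-isopropyl-3-(triethylsilyloxy)hex-5-en-1-yn-1-yl]dimethylsilane | CC(C)[C@](C#C[Si](C)(C)Cc1ccccc1)(O[Si](CC)(CC)CC)CC=C | intermediate
13 | (R)-5-[benzyl(dimethyl)silyl]-3-isopropyl-3-(triethylsilyloxy)pent-4-ynal | CC(C)[C@](C#C[Si](C)(C)Cc1ccccc1)(O[Si](CC)(CC)CC)CC=O | intermediate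
14 | (R)-5-[benzyl(dimethyl)silyl]-3-isopropyl-3-(triethylsilyloxy)pent-4-yn-1-ol | CC(C)[C@](C#C[Si](C)(C)Cc1ccccc1)(O[Si](CC)(CC)CC)CCO | intermediate
15 | (R)-benzyl[5-iodo-3-isopropyl-3-(triethylsilyloxy)pent-1-yn-1-yl]dimethylsilane | CC(C)[C@](C#C[Si](C)(C)Cc1ccccc1)(O[Si](CC)(CC)CC)CCI | intermediate
16 | (S)-glycidol | C1[C@@H](O1)CO | starting material
17 | (R)-2-{[(4-methoxybenzyl)oxy]methyl}oxirane | C1O[C@H]1COCc2ccc(OC)cc2 | intermediate
18 | triethyl phosphonoacetate | CCOC(=O)CP(=O)(OCC)OCC | starting material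
19 | sodium salt of 18 | CCOC(=O)[CH-]P(=O)(OCC)OCC.[Na+] | intermediate
20 | ethyl (1R,2R)-2-{[(4-methoxybenzyl)oxy]methyl}cyclopropane-1-carboxylate | CCOC(=O)[C@@H]1C[C@H]1COCc1ccc(OC)cc1 | intermediate
21 | (1R,2R)-2-{[(4-methoxybenzyl)oxy]methyl}cyclopropane-1-carbaldehyde | O=C[C@@H]1C[C@H]1COCc1ccc(OC)cc1 | intermediate
22 | 1-({[(1R,2R)-2-ethynylcyclopropyl]methoxy}methyl)-4-methoxybenzene | C#C[C@@H]1C[C@H]1COCc1ccc(OC)cc1 | intermediate
23 | lithium acetylide of 22 | [Li+].[C-]#C[C@@H]1C[C@H]1COCc1ccc(OC)cc1 | intermediate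
24 | 1-methoxy-4-({[(1R,2R)-2-(prop-1-yn-1-yl)cyclopropyl]methoxy}methyl)benzene | CC#C[C@@H]1C[C@H]1COCc1ccc(OC)cc1 | intermediate
25 | (E)-alkenylzirconocene chloride from 24 (Zr on C8a, trans to cyclopropane) | Cl[Zr](C1C=CC=C1)(C1C=CC=C1)/C(C)=C/[C@@H]1C[C@H]1COCc1ccc(OC)cc1 | intermediate
26 | 1-[({(1R,2R)-2-[(E)-2-iodoprop-1-en-1-yl]cyclopropyl}methoxy)methyl]-4-methoxybenzene | I/C(C)=C/[C@@H]1C[C@H]1COCc1ccc(OC)cc1 | intermediate
27 | alkylzinc iodide from 15 | CC(C)[C@](C#C[Si](C)(C)Cc1ccccc1)(O[Si](CC)(CC)CC)CC[Zn]I | intermediate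
28 | silylalkyne–vinylcyclopropane (3R, 6R, 7S, E) | CC(C)[C@](C#C[Si](C)(C)Cc1ccccc1)(O[Si](CC)(CC)CC)CC/C(C)=C/[C@@H]1C[C@H]1COCc1ccc(OC)cc1 | intermediate
29 | bicyclic diene with C4 vinylsilane (3R,6R,8aR) | CC(C)[C@]1(O[Si](CC)(CC)CC)CC[C@]2(C)C=C[C@H](COCc3ccc(OC)cc3)CC([Si](C)(C)Cc3ccccc3)=C21 | intermediate
30 | C4 vinyl(dimethyl)silanol with free C3–OH | CC(C)[C@]1(O)CC[C@]2(C)C=C[C@H](COCc3ccc(OC)cc3)CC([Si](C)(C)O)=C21 | intermediate
31 | C3a=C4 enol | CC(C)[C@]1(O)CC[C@]2(C)C=C[C@H](COCc3ccc(OC)cc3)CC(O)=C21 | intermediate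
32 | trans-fused β-hydroxy ketone (3R,3aR,6R,8aR) | CC(C)[C@]1(O)CC[C@]2(C)C=C[C@H](COCc3ccc(OC)cc3)CC(=O)[C@H]21 | intermediate
33 | 3,4-diol (3R,3aS,4S,6R,8aR) | CC(C)[C@]1(O)CC[C@]2(C)C=C[C@H](COCc3ccc(OC)cc3)C[C@H](O)[C@H]21 | intermediate
34 | 4-hydroxybenzoic acid | OC(=O)c1ccc(O)cc1 | starting material
35 | tert-butyldimethylsilyl 4-(tert-butyldimethylsilyloxy)benzoate | CC(C)(C)[Si](C)(C)OC(=O)c1ccc(O[Si](C)(C)C(C)(C)C)cc1 | intermediate
36 | 4-(tert-butyldimethylsilyloxy)benzoic acid | OC(=O)c1ccc(O[Si](C)(C)C(C)(C)C)cc1 | intermediate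
37 | C4 ester with C6–CH2OPMB | CC(C)[C@]1(O)CC[C@]2(C)C=C[C@H](COCc3ccc(OC)cc3)C[C@H](OC(=O)c3ccc(O[Si](C)(C)C(C)(C)C)cc3)[C@H]21 | intermediate
38 | C4 ester with C6–CH2OH | CC(C)[C@]1(O)CC[C@]2(C)C=C[C@H](CO)C[C@H](OC(=O)c3ccc(O[Si](C)(C)C(C)(C)C)cc3)[C@H]21 | intermediate
39 | β,γ-unsaturated aldehyde (6R) | CC(C)[C@]1(O)CC[C@]2(C)C=C[C@H](C=O)C[C@H](OC(=O)c3ccc(O[Si](C)(C)C(C)(C)C)cc3)[C@H]21 | intermediate
40 | conjugated enal, phenol as TBS ether | CC(C)[C@]1(O)CC[C@]2(C)CC=C(C=O)C[C@H](OC(=O)c3ccc(O[Si](C)(C)C(C)(C)C)cc3)[C@H]21 | intermediate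
41 | CNP0267880.1 (3R,3aS,4S,8aR) | CC(C)[C@]1(O)CC[C@]2(C)CC=C(C=O)C[C@H](OC(=O)c3ccc(O)cc3)[C@H]21 | target

**Step count**
Total steps: 21. Longest linear sequence: 15 (steps 1–7, 13–16, 18–21).

**Steps most likely to fail**

1. Step 14.
   - What may go wrong: the methyl group cis to the cyclopropane raises the energy of the s-cis conformer the metal must bind. Insertion also has to join two carbons that each sit next to a fully substituted centre, with the silyl group pressed against C3. The cycloaddition may therefore stall and give way to β-hydride elimination from the allyl-rhodium species or to plain enyne cycloisomerisation.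
   - Fallback (from 28, back to the route at 32): K2CO3 in MeOH removes the alkynyl silane to give the terminal alkyne F1. The same rhodium catalysis applied to this much smaller alkyne terminus should give the 4-unsubstituted bicyclic diene F2.
   - TBAF then frees the tertiary allylic alcohol F3, and VO(acac)2/t-BuOOH epoxidises only the C3a=C4 alkene on the hydroxyl (β) face to give the epoxy alcohol F4.
   - Reductive opening with Cp2TiCl (Cp2TiCl2, Mn, collidine hydrochloride, 1,4-cyclohexadiene) passes through the tertiary C3a radical. This radical should take up hydrogen from the less crowded α face to give the C4-epimeric diol F5. Dess–Martin oxidation of the secondary alcohol then gives 32.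

2. Step 15.
   - What may go wrong: oxidation of the tetrasubstituted, crowded C4–Si bond may be slow, so protodesilylation competes. The basic medium may also cause dehydration or retro-aldol opening of the β-hydroxy ketone before C3a has equilibrated.
   - Fallback (from 29, back to the route at 32): HF·pyridine removes only the TES ether to give the vinylsilane carbinol F6. Hydroxyl-directed epoxidation (VO(acac)2, t-BuOOH) gives the α,β-epoxysilane F7.
   - Dilute H2SO4 in aqueous THF opens F7 at the silicon-bearing carbon and triggers acidic Peterson elimination to the enol. The ketone forms and C3a settles under acid, without base or peroxide.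

3. Step 16.
   - What may go wrong: ligand exchange at the hindered tertiary hydroxyl may be slow. Unbound hydride would then attack from the α face, away from the angular methyl, and facial selectivity would be poor.
   - Fallback (from 32, back to the route at 33): the hydride is tied covalently to the C3 oxygen. Chlorodiisopropylsilane with imidazole and DMAP gives the hydridosilyl ether F8. SnCl4-promoted intramolecular hydrosilylation of the ketone delivers hydrogen from the β face and gives the cyclic silylene acetal F9. HF·pyridine then releases the diol.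

**Further compounds**
F1 | step 14 | terminal alkyne (C-desilylated 28) | CC(C)[C@](C#C)(O[Si](CC)(CC)CC)CC/C(C)=C/[C@@H]1C[C@H]1COCc1ccc(OC)cc1
F2 | step 14 | 4-unsubstituted bicyclic diene, C3 TES ether | CC(C)[C@]1(O[Si](CC)(CC)CC)CC[C@]2(C)C=C[C@H](COCc3ccc(OC)cc3)CC=C21
F3 | step 14 | tertiary allylic alcohol from F2 | CC(C)[C@]1(O)CC[C@]2(C)C=C[C@H](COCc3ccc(OC)cc3)CC=C21
F4 | step 14 | 3a,4-β-epoxy alcohol | CC(C)[C@]1(O)CC[C@]2(C)C=C[C@H](COCc3ccc(OC)cc3)C[C@H]4O[C@]214
F5 | step 14 | C4-epimeric diol (4R, 3a-H α) | CC(C)[C@]1(O)CC[C@]2(C)C=C[C@H](COCc3ccc(OC)cc3)C[C@@H](O)[C@H]21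
F6 | step 15 | vinylsilane carbinol (29 without TES) | CC(C)[C@]1(O)CC[C@]2(C)C=C[C@H](COCc3ccc(OC)cc3)CC([Si](C)(C)Cc3ccccc3)=C21
F7 | step 15 | 3a,4-β-epoxysilane | CC(C)[C@]1(O)CC[C@]2(C)C=C[C@H](COCc3ccc(OC)cc3)C[C@@]4([Si](C)(C)Cc3ccccc3)O[C@]214
F8 | step 16 | C3 diisopropyl(hydrido)silyl ether of 32 | CC(C)[C@]1(O[SiH](C(C)C)C(C)C)CC[C@]2(C)C=C[C@H](COCc3ccc(OC)cc3)CC(=O)[C@H]21
F9 | step 16 | cyclic diisopropylsilylene acetal of 33 | CC(C)[C@]1(O[Si]4(C(C)C)C(C)C)CC[C@]2(C)C=C[C@H](COCc3ccc(OC)cc3)C[C@H](O4)[C@H]21
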